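**Plan**

- Numbering is that of longipinane: C1 ketone, C2=C3(Me), bridgeheads C4 and C11, one-carbon bridges C5 and C10(Me), C6 = CMe2, C7/C8/C9 oxygenated.
- Retrosynthesis: cleave the two angelate C–O bonds; cut C1–C11 and C4–C5 together, which opens the enone ring and the cyclobutane and leaves a cycloheptene (C5=C11) carrying a 3-methylcyclobutenone (C1–C4, a masked vinylketene) on quaternary C10. Cut the cyclobutenone to a C10–CH2CO2H arm (ketene/ethoxyacetylene [2+2], then MeLi), cut C10–C4 by a Claisen retron, and cut the cycloheptenone to 2-methylfuran plus a dimethyl-oxyallyl cation ([4+3]).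
- Forward ring order: seven-membered ring first, then the cyclobutenone, then the six-membered enone ring and the cyclobutane in one rhodium-catalysed event; the esters go on last.
- Enabling feature: C10 holds C4 of the four-carbon unit and alkene carbon C11 one atom apart, and the C5=C11 alkene is flanked by quaternary C6 and C10, so a metallacycle formed there has no exocyclic β-hydrogen and is left to close the cyclobutane.
- Stereochemistry: C7 by enzymatic resolution (the only centre set by catalysis); C8/C9 by osmylation anti to C7–O; C5–OH by 1,3-anti hydride delivery; C10 by [3,3] transfer from C5–O; C4, C5 and C11 relayed from C10 in the key step.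

Key step: step 12

Remark: racemates (4–7) are written as SMILES without stereo marks; 19–21 are mixtures of epimers at the cyclobutenone sp3 carbon (C4), which converge in step 12; catalyst-bound rhodium species are treated as mechanism and carry no number.

**Route**

Step 1
Reactants: 1 2-methylfuran; 2 3-bromo-3-methylbutan-2-one
Product: 4 rac-1,4,4-trimethyl-8-oxabicyclo[3.2.1]oct-6-en-3-one, via oxyallyl cation 3 (not isolated)
Conditions: Et3N, CF3CH2OH, 0 °C to rt, 1 in excess
Reagents that add atoms: none
Why: [4+3] cycloaddition of the furan with the oxyallyl cation set free by dehydrobromination; the unsubstituted furan α-carbon should bond to the more cationic CMe2 terminus, which puts the bridgehead methyl next to CH2 and avoids adjacent quaternary carbons, and the bridge fixes the relative configuration.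

Step 2
Reactants: 4
Product: 7 rac-6-acetoxy-3,7,7-trimethylcyclohepta-2,4-dien-1-one, via silyl ether 5 (not isolated), via alcohol 6 (not isolated)
Conditions: TMSOTf, Et3N, CH2Cl2, 0 °C; MeOH, citric acid (cat.), rt; then Ac2O, pyridine, DMAP, CH2Cl2, 0 °C
Reagents that add atoms: trimethylsilyl trifluoromethanesulfonate C[Si](C)(C)OS(=O)(=O)C(F)(F)F (silicon stays only in 5); acetic anhydride CC(=O)OC(C)=O
Why: silyl-triflate-mediated opening of the oxygen bridge (enol silylation toward C11, then E1cB-type loss of the bridging oxygen from tertiary, allylic C10) is a known way from such [4+3] adducts to 6-silyloxycyclohepta-2,4-dienones and avoids a free alkoxide that could undergo retro-aldol cleavage at quaternary C6; methanolysis and standard acetylation follow.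

Step 3
Reactants: 7
Product: 8 (R)-6-hydroxy-3,7,7-trimethylcyclohepta-2,4-dien-1-one
Conditions: Burkholderia cepacia lipase, phosphate buffer pH 7/MTBE, 30 °C, stopped before half conversion; chromatography
Reagents that add atoms: none
Why: lipase-catalysed kinetic resolution by enantioselective ester hydrolysis; with the CMe2 side as the large and the cis-alkene side as the medium substituent, the empirical size rule for lipases predicts that the (R)-acetate is cleaved, which releases 8 and sets C7.

Step 4
Reactants: 8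
Product: 9 (R)-6-(tert-butyldimethylsilyloxy)-3,7,7-trimethylcyclohepta-2,4-dien-1-one
Conditions: TBSOTf, 2,6-lutidine, CH2Cl2, −78 °C
Reagents that add atoms: tert-butyldimethylsilyl trifluoromethanesulfonate CC(C)(C)[Si](C)(C)OS(=O)(=O)C(F)(F)F
Why: silyl-triflate silylation of a hindered secondary alcohol under weakly basic conditions, so that no alkoxide forms; no stereocentre is touched.

Step 5
Reactants: 9
Product: 10 (4S,5S,6S)-6-(tert-butyldimethylsilyloxy)-4,5-dihydroxy-3,7,7-trimethylcyclohept-2-en-1-one (cis-diol, both hydroxyls trans to the silyloxy group)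
Conditions: OsO4 (cat.), NMO, acetone/H2O, 0 °C to rt
Reagents that add atoms: N-methylmorpholine N-oxide C[N+]1([O-])CCOCC1; water O; osmium tetroxide O=[Os](=O)(=O)=O as oxygen-transfer catalyst
Why: catalytic osmium tetroxide dihydroxylation attacks the more electron-rich γ,δ-alkene of the dienone and adds both oxygens syn from the face opposite the allylic silyloxy group (the usual anti sense for osmylation of allylic ethers), which sets C8 and C9.

Step 6
Reactants: 10
Product: 11 4,5-O-isopropylidene acetal of 10 (cis-fused dioxolane, enone intact)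
Conditions: 2,2-dimethoxypropane, PPTS (cat.), CH2Cl2, rt
Reagents that add atoms: 2,2-dimethoxypropane COC(C)(C)OC
Why: acetal exchange ties the cis-8,9-diol in a dioxolane and leaves no free hydroxyl for the later ketene and organolithium steps.

Step 7
Reactants: 11
Product: 12 (1S,4S,5S,6S)-6-(tert-butyldimethylsilyloxy)-4,5-(isopropylidenedioxy)-3,7,7-trimethylcyclohept-2-en-1-ol (1-OH cis to the 6-silyloxy group)
Conditions: NaBH4, CeCl3·7H2O, MeOH, −78 °C
Reagents that add atoms: none
Why: Luche 1,2-reduction of the enone; hydride should add to the face opposite the C7 silyloxy group (1,3-anti attack, as in 5-substituted cycloalk-2-enones), which gives C5–OH cis to C7–OTBS.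

Step 8
Reactants: 12
Product: 15 ethyl 2-[5-(tert-butyldimethylsilyloxy)-6,7-(isopropylidenedioxy)-1,4,4-trimethylcyclohept-2-en-1-yl]acetate (CH2CO2Et cis to the silyloxy group, trans to the dioxolane), via orthoester 13 (not isolated), via ketene acetal 14 (not isolated)
Conditions: MeC(OEt)3, EtCO2H (cat.), xylene, 140 °C, EtOH distilled off
Reagents that add atoms: triethyl orthoacetate CCOC(C)(OCC)OCC
Why: Johnson–Claisen rearrangement; the [3,3] shift is suprafacial, so the C5–O stereocentre is transferred to quaternary C10 while the C5=C11 alkene is formed.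

Step 9
Reactants: 15
Product: 16 2-[5-(tert-butyldimethylsilyloxy)-6,7-(isopropylidenedioxy)-1,4,4-trimethylcyclohept-2-en-1-yl]acetic acid
Conditions: LiOH, THF/MeOH/H2O, rt; 0.5 M HCl to pH 4, 0 °C
Reagents that add atoms: lithium hydroxide [Li+].[OH-]
Why: saponification of an ethyl ester on a CH2 spacer; the silyl ether and the acetonide are stable to base and to the brief cold acidification.

Step 10
Reactants: 16
Product: 19 3-ethoxy-4-[5-(tert-butyldimethylsilyloxy)-6,7-(isopropylidenedioxy)-1,4,4-trimethylcyclohept-2-en-1-yl]cyclobut-2-en-1-one, via acid chloride 17 (not isolated), via ketene 18 (not isolated)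
Conditions: 1-chloro-N,N,2-trimethylprop-1-en-1-amine, CH2Cl2, 0 °C to rt; then ethoxyacetylene, Et3N, Et2O, rt
Reagents that add atoms: ethoxyacetylene C#COCC; 1-chloro-N,N,2-trimethylprop-1-en-1-amine CC(C)=C(Cl)N(C)C (chlorine stays only in 17)
Why: ketene–alkoxyalkyne [2+2] cycloaddition; the ketene made from 17 with Et3N adds to ethoxyacetylene with its carbonyl carbon on the alkyne CH, which gives the 4-substituted 3-ethoxycyclobutenone, and the neutral chloroenamine activation spares the acetonide.

Step 11
Reactants: 19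
Product: 21 3-methyl-4-[5-(tert-butyldimethylsilyloxy)-6,7-(isopropylidenedioxy)-1,4,4-trimethylcyclohept-2-en-1-yl]cyclobut-2-en-1-one, via lithium alkoxide 20 (not isolated)
Conditions: MeLi, CeCl3, THF, −78 °C; then 0.5 M HCl, THF, 0 °C, brief
Reagents that add atoms: methyllithium [Li]C
Why: 1,2-addition of the methyl-cerium reagent to the vinylogous-ester carbonyl (cerium limits enolisation of the acidic ring CH), then acid-promoted hydrolysis with allylic transposition (Stork–Danheiser type) makes the carbinol carbon C3(Me) and the enol-ether carbon the C1 ketone.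

Step 12
Reactants: 21
Product: 22 7-O-(tert-butyldimethylsilyl)-8,9-O-isopropylidene-7,8,9-trihydroxylongipin-2-en-1-one (tricycle, ring configuration as in the target)
Conditions: [Rh(CO)2Cl]2 (5 mol%, monovalent rhodium), P(C6F5)3 (20 mol%), toluene (0.02 M), CO (1 atm), 110 °C
Reagents that add atoms: none
Why: Proposed new method: the monovalent rhodium should insert into the acyl–C4 bond of the cyclobutenone (both C4 epimers converge), the tethered C5=C11 alkene then inserts into the rhodium–acyl bond to form C1–C11, and reductive elimination from the resulting rhodacyclopentane, whose C4 terminus is allylic, forms C4–C5. The closest known reaction type is the rhodium-catalysed carboacylation of alkenes by C–C activation of cyclobutenones and benzocyclobutenones (intermolecular [4+2] with strained alkenes, intramolecular cut-and-sew with longer tethers); new here is the one-atom tether, so that the second C–C bond closes a cyclobutane. The six-membered enone ring (C1, C2, C3, C4, C10, C11) closes by 6-exo migratory insertion and the cyclobutane (C4, C5, C10, C11) by C(sp3)–C(sp3) reductive elimination from a five-membered metallacycle. C11, C5 and C4 are all set by C10: the one-atom tether can deliver the four-carbon unit only to the alkene face that carries the side chain, the addition is suprafacial, and the cis ring alkene places C6 anti to the new enone bridge. The step needs the [4+2] mode to win over β-hydride elimination, decarbonylation and the thermal vinylketene [2+2] mode: C6 and C10 are quaternary and the only β-hydrogen (on C11) lies inside the metallacycle, CO suppresses decarbonylation, and thermal opening of the cyclobutenone gives the (E)-vinylketene, which cannot reach the alkene and recloses.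

Step 13
Reactants: 22
Product: 23 8,9-O-isopropylidene-7,8,9-trihydroxylongipin-2-en-1-one (free C7–OH)
Conditions: TBAF, THF, 40 °C; aq. NH4Cl
Reagents that add atoms: none
Why: fluoride cleavage of the silyl ether; the acetonide and the enone are inert and no stereocentre is involved.

Step 14
Reactants: 23
Product: 24 7-O-angeloyl-8,9-O-isopropylidene-7,8,9-trihydroxylongipin-2-en-1-one
Conditions: angelic acid, 2,4,6-trichlorobenzoyl chloride, Et3N, toluene, rt; then 23, toluene, 80 °C
Reagents that add atoms: angelic acid ((Z)-2-methylbut-2-enoic acid) C/C=C(/C)C(=O)O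
Why: Yamaguchi-type esterification with the preformed mixed anhydride and no nucleophilic catalyst, conditions known to acylate hindered secondary alcohols with angelic acid without Z to E isomerisation; C7–OH is the only free hydroxyl.

Step 15
Reactants: 24
Product: 25 7-O-angeloyl-7,8,9-trihydroxylongipin-2-en-1-one (free cis-8,9-diol)
Conditions: AcOH/H2O (4:1), 40 °C
Reagents that add atoms: none
Why: mild aqueous-acid acetal hydrolysis frees the cis-8,9-diol; the ester, the enone and the cyclobutane are stable under these conditions.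

Step 16
Reactants: 25
Product: 26 (4R,5S,7S,8S,9S,10R,11R)-7,8-bis(angeloyloxy)-9-hydroxylongipin-2-en-1-one (target)
Conditions: angelic acid, 2,4,6-trichlorobenzoyl chloride, Et3N, toluene, rt (1.1 equiv of mixed anhydride); then 25, toluene, 60 °C
Reagents that add atoms: angelic acid ((Z)-2-methylbut-2-enoic acid) C/C=C(/C)C(=O)O
Why: site-selective Yamaguchi-type monoacylation; C8–OH lies between two CH carbons whereas C9–OH is neopentylic (next to quaternary C10 and syn to its methyl), so one equivalent of the mixed anhydride should acylate C8 and leave C9–OH free.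

**Compound list**

1 | 2-methylfuran | Cc1ccco1 | starting material
2 | 3-bromo-3-methylbutan-2-one | CC(=O)C(C)(C)Br | starting material
3 | 1,1-dimethyl-2-oxidoallyl cation (oxyallyl zwitterion) | C[C+](C)C(=C)[O-] | intermediate (not isolated)
4 | rac-1,4,4-trimethyl-8-oxabicyclo[3.2.1]oct-6-en-3-one | CC12CC(=O)C(C)(C)C(O1)C=C2 | intermediate
5 | rac-3,7,7-trimethyl-6-(trimethylsilyloxy)cyclohepta-2,4-dien-1-one | C[Si](C)(C)OC1C=CC(C)=CC(=O)C1(C)C | intermediate (not isolated)
6 | rac-6-hydroxy-3,7,7-trimethylcyclohepta-2,4-dien-1-one | OC1C=CC(C)=CC(=O)C1(C)C | intermediate (not isolated)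
7 | rac-6-acetoxy-3,7,7-trimethylcyclohepta-2,4-dien-1-one | CC(=O)OC1C=CC(C)=CC(=O)C1(C)C | intermediate
8 | (R)-6-hydroxy-3,7,7-trimethylcyclohepta-2,4-dien-1-one | O[C@@H]1C=CC(C)=CC(=O)C1(C)C | intermediate
9 | (R)-6-(tert-butyldimethylsilyloxy)-3,7,7-trimethylcyclohepta-2,4-dien-1-one | CC(C)(C)[Si](C)(C)O[C@@H]1C=CC(C)=CC(=O)C1(C)C | intermediate
10 | (4S,5S,6S)-6-(tert-butyldimethylsilyloxy)-4,5-dihydroxy-3,7,7-trimethylcyclohept-2-en-1-one | CC(C)(C)[Si](C)(C)O[C@@H]1[C@@H](O)[C@@H](O)C(C)=CC(=O)C1(C)C | intermediate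
11 | 4,5-O-isopropylidene acetal of 10 | CC(C)(C)[Si](C)(C)O[C@@H]1[C@H]2OC(C)(C)O[C@H]2C(C)=CC(=O)C1(C)C | intermediate
12 | (1S,4S,5S,6S)-6-(tert-butyldimethylsilyloxy)-4,5-(isopropylidenedioxy)-3,7,7-trimethylcyclohept-2-en-1-ol | CC(C)(C)[Si](C)(C)O[C@@H]1[C@H]2OC(C)(C)O[C@H]2C(C)=C[C@H](O)C1(C)C | intermediate
13 | mixed diethyl orthoacetate of 12 | CC(C)(C)[Si](C)(C)O[C@@H]1[C@H]2OC(C)(C)O[C@H]2C(C)=C[C@H](OC(C)(OCC)OCC)C1(C)C | intermediate (not isolated)
14 | ketene O-ethyl acetal of 12 | CC(C)(C)[Si](C)(C)O[C@@H]1[C@H]2OC(C)(C)O[C@H]2C(C)=C[C@H](OC(=C)OCC)C1(C)C | intermediate (not isolated)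
15 | ethyl 2-[5-(tert-butyldimethylsilyloxy)-6,7-(isopropylidenedioxy)-1,4,4-trimethylcyclohept-2-en-1-yl]acetate | CC(C)(C)[Si](C)(C)O[C@@H]1[C@H]2OC(C)(C)O[C@H]2[C@](C)(CC(=O)OCC)C=CC1(C)C | intermediate
16 | the corresponding acetic acid | CC(C)(C)[Si](C)(C)O[C@@H]1[C@H]2OC(C)(C)O[C@H]2[C@](C)(CC(=O)O)C=CC1(C)C | intermediate
17 | the corresponding acid chloride | CC(C)(C)[Si](C)(C)O[C@@H]1[C@H]2OC(C)(C)O[C@H]2[C@](C)(CC(=O)Cl)C=CC1(C)C | intermediate (not isolated)
18 | the corresponding ketene | CC(C)(C)[Si](C)(C)O[C@@H]1[C@H]2OC(C)(C)O[C@H]2[C@](C)(C=C=O)C=CC1(C)C | intermediate (not isolated)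
19 | 3-ethoxy-4-(cycloheptenyl)cyclobut-2-en-1-one (epimers at the cyclobutenone CH) | CC(C)(C)[Si](C)(C)O[C@@H]1[C@H]2OC(C)(C)O[C@H]2[C@](C)(C3C(=O)C=C3OCC)C=CC1(C)C | intermediate
20 | lithium 3-ethoxy-1-methyl-4-(cycloheptenyl)cyclobut-2-en-1-olate | CC(C)(C)[Si](C)(C)O[C@@H]1[C@H]2OC(C)(C)O[C@H]2[C@](C)(C3C(C)([O-])C=C3OCC)C=CC1(C)C.[Li+] | intermediate (not isolated)
21 | 3-methyl-4-(cycloheptenyl)cyclobut-2-en-1-one (epimers at the cyclobutenone CH) | CC(C)(C)[Si](C)(C)O[C@@H]1[C@H]2OC(C)(C)O[C@H]2[C@](C)(C3C(=O)C=C3C)C=CC1(C)C | intermediate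
22 | 7-O-(tert-butyldimethylsilyl)-8,9-O-isopropylidene-7,8,9-trihydroxylongipin-2-en-1-one | CC(C)(C)[Si](C)(C)O[C@@H]1[C@H]2OC(C)(C)O[C@H]2[C@]3(C)[C@H]4C(C)=CC(=O)[C@@H]3[C@H]4C1(C)C | intermediate
23 | 8,9-O-isopropylidene-7,8,9-trihydroxylongipin-2-en-1-one | O[C@@H]1[C@H]2OC(C)(C)O[C@H]2[C@]3(C)[C@H]4C(C)=CC(=O)[C@@H]3[C@H]4C1(C)C | intermediate
24 | 7-O-angeloyl-8,9-O-isopropylidene-7,8,9-trihydroxylongipin-2-en-1-one | C/C=C(/C)C(=O)O[C@@H]1[C@H]2OC(C)(C)O[C@H]2[C@]3(C)[C@H]4C(C)=CC(=O)[C@@H]3[C@H]4C1(C)C | intermediate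
25 | 7-O-angeloyl-7,8,9-trihydroxylongipin-2-en-1-one | C/C=C(/C)C(=O)O[C@@H]1[C@@H](O)[C@@H](O)[C@]2(C)[C@H]3C(C)=CC(=O)[C@@H]2[C@H]3C1(C)C | intermediate
26 | (4R,5S,7S,8S,9S,10R,11R)-7,8-bis(angeloyloxy)-9-hydroxylongipin-2-en-1-one | C/C=C(/C)C(=O)O[C@@H]1[C@@H](OC(=O)/C(C)=C\C)C(C)(C)[C@@H]2[C@H]3C(=O)C=C(C)[C@@H]2[C@@]3(C)[C@@H]1O | target

**Count**

Total step count: 16. Longest linear sequence: 16 steps (1 and 2 to 26).

**Steps most likely to fail**

Step 12 (proposed new method). The reductive elimination that must close the four-membered ring may be too slow, so that decarbonylation or reversion take over, or the hindered alkene may not insert at all. The fallback is rhodium-free and stepwise; it sets out from acid 16 and returns at 22. Acid chloride 17, made as in step 10, is coupled with ethynyltributylstannane (PdCl2(PPh3)2, divalent palladium, Stille acylation) to give the terminal ynone F1. mCPBA epoxidises the C5=C11 alkene from the face opposite the side chain and the silyloxy group to give the epoxide F2. Cp2TiCl (trivalent titanium, from Cp2TiCl2 and Zn) opens the epoxide reductively; the C11 radical closes 6-endo onto the ynone and gives the cis-fused hydroxy enone F3, with the C1–C11 bond made and the C5 hydroxyl trans to it, while the unproductive C5 radical is deoxygenated back to F1. Mesylation gives the mesylate F4. LDA forms the α′-enolate at C4, which displaces the mesylate with inversion (4-exo-tet intramolecular enolate alkylation, the classical closure of bicyclo[3.1.1]heptanones) to give the bridged enone F5, which has the C4–C5 bond, the ketone at C3 and the alkene at C1=C2. MeLi/CeCl3 gives the tertiary allylic alcohol F6, and PCC brings about the oxidative 1,3-transposition to 22.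

Step 16. Site discrimination between the C8 and C9 hydroxyls may be poor, or the acyl group may migrate between them. The fallback differentiates by geometry instead of by rate; it sets out from 22 and returns at 26. Aqueous HF in MeCN removes the silyl ether and the acetonide to give the triol F7. Butane-2,3-dione, HC(OMe)3 and CSA in MeOH protect only the trans-7,8-diol as the butane-2,3-diacetal F8. Allyl chloroformate and pyridine cap C9–OH as the allyl carbonate F9. TFA/H2O removes the diacetal to give the 7,8-diol F10. Exhaustive angeloylation with the same mixed anhydride (excess, 90 °C) gives the diester F11, and Pd(PPh3)4 (zerovalent palladium) with morpholine removes the allyl carbonate to give 26.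

Step 3. The lipase may not turn over this α-quaternary acetate, or its discrimination between the enantiomers may be low. The fallback separates the enantiomers physically; it sets out from 7 and returns at 8. Preparative chromatography of 7 on a chiral stationary phase (supercritical CO2/MeOH) gives the (R)-acetate F12, which pig liver esterase at pH 7 cleaves to 8 without an alkoxide being formed.

**Further compounds**

F1 | step 12 | 1-[5-(tert-butyldimethylsilyloxy)-6,7-(isopropylidenedioxy)-1,4,4-trimethylcyclohept-2-en-1-yl]but-3-yn-2-one | CC(C)(C)[Si](C)(C)O[C@@H]1[C@H]2OC(C)(C)O[C@H]2[C@](C)(CC(=O)C#C)C=CC1(C)C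
F2 | step 12 | 2,3-epoxide of F1 (oxirane trans to the ynone side chain) | CC(C)(C)[Si](C)(C)O[C@@H]1[C@H]2OC(C)(C)O[C@H]2[C@](C)(CC(=O)C#C)[C@H]3O[C@H]3C1(C)C
F3 | step 12 | cis-fused bicyclo[5.4.0]undecenone with C3 ketone, C1=C2 alkene and C5 hydroxyl trans to C1 | CC(C)(C)[Si](C)(C)O[C@@H]1[C@H]2OC(C)(C)O[C@H]2[C@]3(C)CC(=O)C=C[C@@H]3[C@@H](O)C1(C)C
F4 | step 12 | methanesulfonate of F3 | CC(C)(C)[Si](C)(C)O[C@@H]1[C@H]2OC(C)(C)O[C@H]2[C@]3(C)CC(=O)C=C[C@@H]3[C@@H](OS(C)(=O)=O)C1(C)C
F5 | step 12 | 7-O-(tert-butyldimethylsilyl)-8,9-O-isopropylidene-3-nor-methyl-longipin-1-en-3-one (ketone at C3, alkene C1=C2) | CC(C)(C)[Si](C)(C)O[C@@H]1[C@H]2OC(C)(C)O[C@H]2[C@]3(C)[C@H]4C(=O)C=C[C@@H]3[C@H]4C1(C)C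
F6 | step 12 | tertiary allylic alcohol from F5 and MeLi (3-hydroxy-3-methyl, alkene C1=C2, epimers at C3) | CC(C)(C)[Si](C)(C)O[C@@H]1[C@H]2OC(C)(C)O[C@H]2[C@]3(C)[C@H]4C(C)(O)C=C[C@@H]3[C@H]4C1(C)C
F7 | step 16 | 7,8,9-trihydroxylongipin-2-en-1-one (triol) | O[C@@H]1[C@@H](O)[C@@H](O)[C@]2(C)[C@H]3C(C)=CC(=O)[C@@H]2[C@H]3C1(C)C
F8 | step 16 | 7,8-O-(2,3-dimethoxybutane-2,3-diyl) acetal of F7 (free C9–OH) | [C@H]15O[C@@](C)(OC)[C@](C)(OC)O[C@H]5[C@@H](O)[C@]2(C)[C@H]3C(C)=CC(=O)[C@@H]2[C@H]3C1(C)C
F9 | step 16 | 9-O-allyloxycarbonyl derivative of F8 | [C@H]15O[C@@](C)(OC)[C@](C)(OC)O[C@H]5[C@@H](OC(=O)OCC=C)[C@]2(C)[C@H]3C(C)=CC(=O)[C@@H]2[C@H]3C1(C)C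
F10 | step 16 | 9-O-allyloxycarbonyl-7,8,9-trihydroxylongipin-2-en-1-one (free 7,8-diol) | O[C@@H]1[C@@H](O)[C@@H](OC(=O)OCC=C)[C@]2(C)[C@H]3C(C)=CC(=O)[C@@H]2[C@H]3C1(C)C
F11 | step 16 | 7,8-di-O-angeloyl-9-O-allyloxycarbonyl-7,8,9-trihydroxylongipin-2-en-1-one | C/C=C(/C)C(=O)O[C@@H]1[C@@H](OC(=O)/C(C)=C\C)[C@@H](OC(=O)OCC=C)[C@]2(C)[C@H]3C(C)=CC(=O)[C@@H]2[C@H]3C1(C)C
F12 | step 3 | (R)-6-acetoxy-3,7,7-trimethylcyclohepta-2,4-dien-1-one | CC(=O)O[C@@H]1C=CC(C)=CC(=O)C1(C)C
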